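## Structural features

The target is a 3,4-dibenzylbutyrolactone lignan. It has one five-membered lactone (O1, C2 carbonyl, C3, C4, C5 methylene), with a 3,4,5-trimethoxybenzyl group on C3 and a 4-hydroxy-3,5-dimethoxybenzyl (syringyl) group on C4. C3 and C4 are the only stereocentres; they are adjacent, both R, and hold the two benzyl groups trans. C3 is α to the lactone carbonyl and can be epimerised, trans being the thermodynamic arrangement, whereas C4 is not acidic and must be set absolutely. The fragile groups are the free electron-rich phenol (base, one-electron oxidants), the lactone (hydride, hydroxide) and the C3–H. The real difficulty is that the two aryl rings differ only at a para oxygen far from the lactone, so the C2–C3–C4–C5 core with its two benzyl arms is nearly symmetric. The carbonyl must end up on the trimethoxybenzyl side and C4 must be R, so the two arylpropanoid halves have to be told apart in oxidation level and in chirality. The key step uses the fact that the C3–C4 bond joins two carbons that are each α to a carboxyl-derived carbon (C3 next to C2, C4 next to C5). The core is thus a 2,3-dibenzylsuccinate with one carboxyl reduced, and the bond can be made by uniting two 3-arylpropanoyl enolates at their α-carbons.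

## Logic of the disconnections

**15 ⇒ 14.** The phenolic O–H of 15 is traced back to an O–benzyl bond. A free syringyl phenol would be deprotonated by the amide base and oxidised by the metal oxidant of the key step. A benzyl ether survives base, hydride, catalytic acid and amine base, and leaves under neutral hydrogenolysis. The gain is that no earlier intermediate carries an acidic or oxidisable aryl O–H. The forward step must remove only the O–benzyl group and leave the C5–O1 bond, the C–benzyl bonds and C3 alone.

**14 ⇒ 13.** The lactone is opened at the O1–C2 acyl–oxygen bond, giving an acyclic γ-hydroxy ester. This is the only ring, so the problem becomes acyclic with two termini at different oxidation levels. Because C3 of 14 can be equilibrated to trans, the C3 configuration need not be secured earlier. The forward step must cleave the tert-butyl ester without harming the benzyl ether, and the base must touch C3 only.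

**13 ⇒ 12.** The C5 carbinol is traced back to an imide carbonyl carrying the auxiliary (the two C5–H bonds are replaced by C5=O and a C5–N bond). An acyl carbon at C5 makes C4 enolisable and brings in the chiral controller. It also keeps the two carboxyl termini distinct, since the imide is reducible and the tert-butyl ester is not. The forward step needs hydride attack at the exocyclic imide carbonyl only, not at the ring carbamate or the ester, and no ring closure while hydride is still present.

**12 ⇒ 7 + 9.** The central C3–C4 bond is cut. Both carbons are α to carbonyls and so have the same polarity; the forward union therefore needs an oxidant. The gain is the largest of the plan, because it gives two simple 3-arylpropanoyl derivatives of similar size in a convergent route. The forward step must favour cross- over homo-coupling and must control the face of the imide α-carbon (C4). Control at C3 is not demanded.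

**7 ⇒ 4 + 5.** The N–acyl bond is cut to a carboxylic acid and the commercial auxiliary. The forward acylation must activate the acid without touching the benzyl ether.

**4 ⇒ 2 ⇒ 1.** The O–benzyl bond of 4 is cut to give 2, and the saturated side chain of 2 is traced to the C=C of 1. The order is forced, because hydrogenation after benzylation would strip the benzyl group. Benzylation also esterifies the carboxyl (3), so the forward step must include a saponification.

**9 ⇒ 8.** The ester C–O bond is cut to the commercial acid. The tert-butyl group is chosen because it suppresses Claisen self-condensation of the enolate, resists hydride and later leaves under acid. The forward esterification should avoid free tert-butyl cations near the electron-rich ring.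

## Other disconnections considered

**Alternative 1:** The cut removes O1–C2 and C2–C3 together, so that C2 comes from carbon monoxide and the rest of the ring from the homopropargylic alcohol A1.

- **Forward step.** PdCl2(PPh3)2 (divalent palladium) with SnCl2 under CO would turn the hydroxyl of A1 into an alkoxycarbonyl–palladium unit. This would add syn across the alkyne in a 5-exo mode, and protonolysis would give the (E)-benzylidene lactone A2.
- **In favour.** Ring and carbonyl arrive in one step. The hydroxyl dictates where the carbonyl sits, so the near-symmetry problem does not arise. C4 is never α to a carbonyl and cannot epimerise. One hydrogenation could reduce the exocyclic alkene and remove the benzyl ether of A2; on this point the alternative is better than the chosen plan, which spends a separate step on debenzylation.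
- **Against.** C4 must be built into A1 beforehand as a propargylic carbon bearing CH2OH and an arylmethyl group. That would need an auxiliary alkylation, passage through an α-branched aldehyde prone to racemisation, an alkyne homologation and an aryl–alkyne coupling. CO under pressure and a tin salt are less convenient. Hydrogenation of A2 is expected to deliver hydrogen anti to the C4 substituent and give the cis lactone, so the same C3 equilibration would still be needed.
- **Comparison.** Structurally, this key step closes the ring but creates no stereocentre, whereas the chosen coupling closes no ring but makes the C3–C4 bond and C4 together. Mechanistically it is a catalytic two-electron carbonylation without homodimer by-products, which is equal or better than a stoichiometric one-electron oxidation. In step economy, A1 is estimated at six or more steps against three for 7, so the total would be higher.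

**Alternative 2:** The cut is the bond between C4 and its benzylic CH2.

- **Forward step.** The enamine from the aldehyde ester A3 and a chiral diarylprolinol silyl ether would add in a 1,6 sense to the exocyclic carbon of the quinone methide A4. A4 would be generated in situ from a syringyl precursor with a benzylic leaving group. Rearomatisation and iminium hydrolysis would give the aldehyde A5 with C4 set by the catalyst. Reduction of the formyl group and lactonisation would give A6, and trans-selective enolate alkylation with the bromide A7 would install C3.
- **In favour.** Chirality is catalytic rather than stoichiometric (better than the chosen plan). The phenol is the enabling element, so no protecting group is needed up to A6 (better). C2 and C5 are already differentiated in A3 (equal). C3 would be set by kinetic trans alkylation rather than by equilibration (equal or better).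
- **Against.** A4 has no stabilising substituent on the exocyclic carbon and no bulky ortho groups. Such a methide is expected to oligomerise and to add water or the amine catalyst in competition with the enamine. The stereocentre of A5 is α to an aldehyde and could racemise through the same enamine. Alkylation of A6 would need the phenol protected, or a dianion with competing O-alkylation, which brings back a protection and a deprotection.
- **Comparison.** Structurally, the bond formed lies at the periphery of the core and leaves a second C–C bond to be made; the chosen plan forms the central bond and finishes the skeleton in one step. Mechanistically it is a polar 1,6-addition under catalyst control, against an auxiliary-controlled oxidative union. In step economy it is about six steps in the best case (shorter than eight), but seven to eight once the phenol is protected, and the risk sits in a methide far less stabilised than those of the closest analogies.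

**Alternative 3:** The cut removes both ring–benzyl bonds, C4–C(benzylic) and C3–CH2Ar.

- **Forward step.** The lithiated dithiane A9 would add to C4 of the butenolide A8 anti to the menthyloxy group. The lactone enolate so formed would be trapped at C3 by the bromide A7, anti to the new C4 substituent, giving A10.
- **In favour.** Two C–C bonds and both stereocentres form in one flask, with C3 set kinetically trans (better than the chosen plan on both counts). Induction comes from a rigid ring rather than from an enolate aggregate. There is no homodimer problem.
- **Against.** A10 carries three features foreign to the target: the dithiane at the benzylic carbon, the acetal at C5 and the benzyl ether. The end game would need desulfurisation with excess Raney Ni (which might also remove the benzyl ether, a possible saving). It would also need acetal hydrolysis, reduction of the liberated aldehyde and relactonisation, with C3 exposed to base. A8 needs prior preparation and separation from its acetal epimer, and A9 must be made as well.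
- **Comparison.** Both plans use a stoichiometric chiral controller (equal). The alternative builds more per step but then spends about three steps removing scaffolding, so the total (about eight to nine with A8 and A9) is equal to or slightly above the chosen plan. Thiol and excess Raney Ni are practical drawbacks; the chosen plan's drawbacks are the stoichiometric oxidant and the uncontrolled C3, which is repaired by equilibration.

Key step: step 5

Remark on the chemistry: the chelated imide enolate is assumed to react on the face away from the 4-benzyl group in the oxidative coupling as it does in polar alkylations. Any epimer at the ester α-carbon is carried unseparated with 12 and 13 and converges in step 7.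

## Route

Step 1
Reactants: 1 sinapic acid, (E)-3-(4-hydroxy-3,5-dimethoxyphenyl)prop-2-enoic acid
Product: 2 3-(4-hydroxy-3,5-dimethoxyphenyl)propanoic acid
Conditions: H2 (1 atm), 10% Pd/C, MeOH, rt
Reagents that add atoms: none
Why: Heterogeneous catalytic hydrogenation of a cinnamic acid C=C; arene, phenol and acid are inert. It is placed before benzylation because the same conditions would cleave a benzyl ether.

Step 2
Reactants: 2 3-(4-hydroxy-3,5-dimethoxyphenyl)propanoic acid
Product: 4 3-(4-benzyloxy-3,5-dimethoxyphenyl)propanoic acid, via benzyl 3-(4-benzyloxy-3,5-dimethoxyphenyl)propanoate 3 (not isolated)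
Conditions: BnBr (2.3 equiv), K2CO3, DMF, 60 °C; then 2 M NaOH, MeOH, 60 °C; HCl to pH 2
Reagents that add atoms: benzyl bromide, BrCc1ccccc1; sodium hydroxide, [Na+].[OH-] (one carboxyl oxygen of 4 comes from hydroxide)
Why: Williamson ether synthesis in which phenoxide and carboxylate are both benzylated, then saponification of the benzyl ester in the same pot. The aryl benzyl ether is stable to hydroxide.

Step 3
Reactants: 4 3-(4-benzyloxy-3,5-dimethoxyphenyl)propanoic acid; 5 (S)-4-benzyloxazolidin-2-one
Product: 7 (S)-4-benzyl-3-[3-(4-benzyloxy-3,5-dimethoxyphenyl)propanoyl]oxazolidin-2-one, via 3-(4-benzyloxy-3,5-dimethoxyphenyl)propanoic pivalic anhydride 6 (not isolated)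
Conditions: PivCl, Et3N, THF, −20 °C; then 5, LiCl, −20 °C to rt
Reagents that add atoms: none
Why: Mixed-anhydride N-acylation of an oxazolidinone promoted by LiCl and Et3N; the nitrogen attacks the unhindered acyl carbon rather than the pivaloyl carbon. The stereocentre of 5 is not involved.

Step 4
Reactants: 8 3-(3,4,5-trimethoxyphenyl)propanoic acid
Product: 9 tert-butyl 3-(3,4,5-trimethoxyphenyl)propanoate
Conditions: t-BuOH (3 equiv), DCC, DMAP (cat.), CH2Cl2, 0 °C to rt
Reagents that add atoms: tert-butanol, CC(C)(C)O
Why: Steglich esterification through the O-acylisourea and the acylpyridinium ion. No free tert-butyl cation is formed, so the electron-rich ring is not alkylated.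

Step 5
Reactants: 7 (S)-4-benzyl-3-[3-(4-benzyloxy-3,5-dimethoxyphenyl)propanoyl]oxazolidin-2-one; 9 tert-butyl 3-(3,4,5-trimethoxyphenyl)propanoate
Product: 12 tert-butyl (2R,3R)-4-[(S)-4-benzyl-2-oxooxazolidin-3-yl]-3-(4-benzyloxy-3,5-dimethoxybenzyl)-4-oxo-2-(3,4,5-trimethoxybenzyl)butanoate, via imide lithium (Z)-enolate 10 (not isolated), via ester lithium enolate 11 (not isolated)
Conditions: 7 (1 equiv), 9 (1.5 equiv), LiN(i-Pr)2 (2.6 equiv), THF, −78 °C, 30 min; Fe(acac)3 (2.5 equiv), −78 °C to rt; aq. NH4Cl
Reagents that add atoms: none
Why: Oxidative enolate heterocoupling, a known reaction type for the pairing of an N-acyloxazolidinone enolate with an ester enolate under Fe(acac)3 (trivalent iron) or copper bis(2-ethylhexanoate) (divalent copper): LiN(i-Pr)2 converts 7 and 9 into the lithium enolates 10 and 11, which are expected to form mixed aggregates, and leaves the benzyl ether untouched at −78 °C. One-electron transfer from one enolate to Fe(acac)3 gives a metal-associated α-carbonyl radical that is captured at carbon by the other enolate; a second one-electron oxidation of the resulting radical anion gives the neutral 1,4-dicarbonyl compound, so that the C3–C4 bond (lactone numbering) is formed between two carbons of like polarity. No ring is closed. C4 (imide α-carbon) is controlled by the auxiliary: in the chelated (Z)-enolate 10 the 4-benzyl group covers one face and the new bond forms on the other, the same facial sense as in alkylations of such enolates, which corresponds to R with the (S)-auxiliary. C3 (ester α-carbon) is controlled only by the mutual approach of the two trisubstituted carbons and is expected to be set less cleanly; the route does not rely on it, because C3 becomes the epimerisable lactone α-carbon and any epimer carried along converges in step 7. The selectivity that the step needs is cross- over homo-coupling: the different oxidation potentials and aggregation of an imide and an ester enolate favour the mixed pair, and the inexpensive ester 9 is used in excess so that the imide 7 is the limiting partner. The tert-butyl group suppresses Claisen condensation of 11 and leaves the two carbonyls of 12 distinguishable (reducible imide, hydride-inert ester), which fixes C5 and C2. Should Fe(acac)3 give mainly homodimers, copper bis(2-ethylhexanoate) is the alternative oxidant of the same reaction type.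

Step 6
Reactants: 12 tert-butyl (2R,3R)-4-[(S)-4-benzyl-2-oxooxazolidin-3-yl]-3-(4-benzyloxy-3,5-dimethoxybenzyl)-4-oxo-2-(3,4,5-trimethoxybenzyl)butanoate
Product: 13 tert-butyl (2R,3R)-3-(4-benzyloxy-3,5-dimethoxybenzyl)-4-hydroxy-2-(3,4,5-trimethoxybenzyl)butanoate
Conditions: LiBH4 (2 equiv), H2O (1 equiv), Et2O–THF, 0 °C; aq. NH4Cl
Reagents that add atoms: none
Why: Reductive cleavage of an N-acyloxazolidinone by LiBH4: hydride adds to the exocyclic imide carbonyl, the auxiliary 5 is expelled and the aldehyde is reduced on to the primary alcohol. The tert-butyl ester is inert at 0 °C and neither stereocentre takes part.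

Step 7
Reactants: 13 tert-butyl (2R,3R)-3-(4-benzyloxy-3,5-dimethoxybenzyl)-4-hydroxy-2-(3,4,5-trimethoxybenzyl)butanoate
Product: 14 (3R,4R)-4-(4-benzyloxy-3,5-dimethoxybenzyl)-3-(3,4,5-trimethoxybenzyl)dihydrofuran-2(3H)-one
Conditions: TsOH·H2O (0.2 equiv), toluene, 80 °C; then DBU (2 equiv), 80 °C
Reagents that add atoms: none
Why: Acid-catalysed cleavage of the tert-butyl ester with 5-exo-trig lactonisation by the primary hydroxyl; DBU then equilibrates C3 through the lactone enolate to the thermodynamically preferred trans-3,4 arrangement, which converges any material epimeric at C3. C4 is not acidic and keeps its configuration.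

Step 8
Reactants: 14 (3R,4R)-4-(4-benzyloxy-3,5-dimethoxybenzyl)-3-(3,4,5-trimethoxybenzyl)dihydrofuran-2(3H)-one
Product: 15 (3R,4R)-4-(4-hydroxy-3,5-dimethoxybenzyl)-3-(3,4,5-trimethoxybenzyl)dihydrofuran-2(3H)-one
Conditions: H2 (1 atm), 10% Pd/C, EtOAc–EtOH, rt
Reagents that add atoms: none
Why: Hydrogenolysis of an aryl benzyl ether under neutral conditions; the lactone, the methyl ethers and both stereocentres are unaffected.

## Compound list

1 | sinapic acid, (E)-3-(4-hydroxy-3,5-dimethoxyphenyl)prop-2-enoic acid | COc1cc(/C=C/C(=O)O)cc(OC)c1O | starting material
2 | 3-(4-hydroxy-3,5-dimethoxyphenyl)propanoic acid | COc1cc(CCC(=O)O)cc(OC)c1O | intermediate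
3 | benzyl 3-(4-benzyloxy-3,5-dimethoxyphenyl)propanoate | COc1cc(CCC(=O)OCc2ccccc2)cc(OC)c1OCc1ccccc1 | intermediate
4 | 3-(4-benzyloxy-3,5-dimethoxyphenyl)propanoic acid | COc1cc(CCC(=O)O)cc(OC)c1OCc1ccccc1 | intermediate
5 | (S)-4-benzyloxazolidin-2-one | O=C1OC[C@H](Cc2ccccc2)N1 | starting material
6 | 3-(4-benzyloxy-3,5-dimethoxyphenyl)propanoic pivalic anhydride | COc1cc(CCC(=O)OC(=O)C(C)(C)C)cc(OC)c1OCc1ccccc1 | intermediate
7 | (S)-4-benzyl-3-[3-(4-benzyloxy-3,5-dimethoxyphenyl)propanoyl]oxazolidin-2-one | COc1cc(CCC(=O)N2[C@@H](Cc3ccccc3)COC2=O)cc(OC)c1OCc1ccccc1 | intermediate
8 | 3-(3,4,5-trimethoxyphenyl)propanoic acid | COc1cc(CCC(=O)O)cc(OC)c1OC | starting material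
9 | tert-butyl 3-(3,4,5-trimethoxyphenyl)propanoate | COc1cc(CCC(=O)OC(C)(C)C)cc(OC)c1OC | intermediate
10 | lithium (Z)-1-[(S)-4-benzyl-2-oxooxazolidin-3-yl]-3-(4-benzyloxy-3,5-dimethoxyphenyl)prop-1-en-1-olate | COc1cc(C/C=C(\[O-])N2[C@@H](Cc3ccccc3)COC2=O)cc(OC)c1OCc1ccccc1.[Li+] | intermediate
11 | lithium 1-tert-butoxy-3-(3,4,5-trimethoxyphenyl)prop-1-en-1-olate (O–Li trans to the arylmethyl group) | COc1cc(C/C=C(/[O-])OC(C)(C)C)cc(OC)c1OC.[Li+] | intermediate
12 | tert-butyl (2R,3R)-4-[(S)-4-benzyl-2-oxooxazolidin-3-yl]-3-(4-benzyloxy-3,5-dimethoxybenzyl)-4-oxo-2-(3,4,5-trimethoxybenzyl)butanoate | COc1cc(C[C@@H](C(=O)N2[C@@H](Cc3ccccc3)COC2=O)[C@@H](Cc2cc(OC)c(OC)c(OC)c2)C(=O)OC(C)(C)C)cc(OC)c1OCc1ccccc1 | intermediate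
13 | tert-butyl (2R,3R)-3-(4-benzyloxy-3,5-dimethoxybenzyl)-4-hydroxy-2-(3,4,5-trimethoxybenzyl)butanoate | COc1cc(C[C@@H](CO)[C@@H](Cc2cc(OC)c(OC)c(OC)c2)C(=O)OC(C)(C)C)cc(OC)c1OCc1ccccc1 | intermediate
14 | (3R,4R)-4-(4-benzyloxy-3,5-dimethoxybenzyl)-3-(3,4,5-trimethoxybenzyl)dihydrofuran-2(3H)-one | COc1cc(C[C@H]2COC(=O)[C@@H]2Cc2cc(OC)c(OC)c(OC)c2)cc(OC)c1OCc1ccccc1 | intermediate
15 | (3R,4R)-4-(4-hydroxy-3,5-dimethoxybenzyl)-3-(3,4,5-trimethoxybenzyl)dihydrofuran-2(3H)-one | COc1cc(C[C@H]2COC(=O)[C@@H]2Cc2cc(OC)c(OC)c(OC)c2)cc(OC)c1O | target

## Step count and least certain steps

Total step count: 8. Longest linear sequence: 7 steps (steps 1, 2, 3, 5, 6, 7, 8, from 1 to 15); the ester arm joins after one step (step 4).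

**Step 5 (key step).**
- What may go wrong: homocoupling of each enolate in competition with the cross union, and thermal breakdown of the imide enolate before it is oxidised. Cross-selectivity rests on modest differences in oxidation potential and on mixed aggregation, and both may be shifted by the two electron-rich aryl groups. Poor control at the ester α-carbon is tolerated.
- If the facial sense at C4 proved opposite to the one assumed, the enantiomeric auxiliary would correct it without changing the route.
- Fallback: it sets out from 7 and returns to the route at 14. The sodium enolate of 7 (NaN(SiMe3)2, THF, −78 °C) would be alkylated with tert-butyl bromoacetate on the face away from the auxiliary benzyl group. This would give tert-butyl (R)-4-[(S)-4-benzyl-2-oxooxazolidin-3-yl]-3-(4-benzyloxy-3,5-dimethoxybenzyl)-4-oxobutanoate F1. LiBH4 reduction as in step 6 would give tert-butyl (R)-3-(4-benzyloxy-3,5-dimethoxybenzyl)-4-hydroxybutanoate F2. Acid-catalysed closure as in step 7 would give (R)-4-(4-benzyloxy-3,5-dimethoxybenzyl)dihydrofuran-2(3H)-one F3. The lithium enolate of F3 (LiN(SiMe3)2, THF, −78 °C) would then be alkylated with 3,4,5-trimethoxybenzyl bromide (the electrophile A7) anti to the C4 substituent, giving 14 directly. This replaces the oxidative union by two polar alkylations, still forms the C3–C4 bond at the imide stage, sets C3 kinetically and costs two more steps.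

**Step 6.**
- What may go wrong: hydride attack at the ring carbamate carbonyl instead of the exocyclic one, because the exocyclic carbonyl is flanked by two branched carbons. A second risk is premature closure of the alkoxide onto the ester, followed by over-reduction of the lactone while hydride is still present.
- Fallback: it sets out from 12 and returns at 13. LiOH with H2O2 (THF–H2O, 0 °C) would cleave the auxiliary by hydroperoxide attack at the exocyclic carbonyl. This would give (2R,3R)-2-(4-benzyloxy-3,5-dimethoxybenzyl)-4-tert-butoxy-4-oxo-3-(3,4,5-trimethoxybenzyl)butanoic acid F4. BH3·SMe2 (THF, 0 °C) would then reduce the free acid in the presence of the tert-butyl ester to give 13.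

**Step 7.**
- What may go wrong: incomplete convergence of the C3 epimers (slow enolisation, or an equilibrium not fully on the trans side). The acid may also cause loss of the hindered aryl benzyl ether or ring alkylation by the tert-butyl cation that is released.
- Fallback: it sets out from 13 and returns at 14 and makes no new compound (F0). Catalytic KOt-Bu in THF at rt would close the ring by alkoxide acyl substitution on the tert-butyl ester. The tert-butoxide expelled would serve as the base that equilibrates C3. Acid then never meets the benzyl ether or the arenes, and ring closure and equilibration become a single base-mediated event.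

## Further compounds

F1 | step 5 | tert-butyl (R)-4-[(S)-4-benzyl-2-oxooxazolidin-3-yl]-3-(4-benzyloxy-3,5-dimethoxybenzyl)-4-oxobutanoate | COc1cc(C[C@@H](C(=O)N2[C@@H](Cc3ccccc3)COC2=O)CC(=O)OC(C)(C)C)cc(OC)c1OCc1ccccc1
F2 | step 5 | tert-butyl (R)-3-(4-benzyloxy-3,5-dimethoxybenzyl)-4-hydroxybutanoate | COc1cc(C[C@@H](CO)CC(=O)OC(C)(C)C)cc(OC)c1OCc1ccccc1
F3 | step 5 | (R)-4-(4-benzyloxy-3,5-dimethoxybenzyl)dihydrofuran-2(3H)-one | COc1cc(C[C@H]2COC(=O)C2)cc(OC)c1OCc1ccccc1
F4 | step 6 | (2R,3R)-2-(4-benzyloxy-3,5-dimethoxybenzyl)-4-tert-butoxy-4-oxo-3-(3,4,5-trimethoxybenzyl)butanoic acid | COc1cc(C[C@@H](C(=O)O)[C@@H](Cc2cc(OC)c(OC)c(OC)c2)C(=O)OC(C)(C)C)cc(OC)c1OCc1ccccc1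
F0 | step 7 | none | none
A1 | alternative 1 | (R)-2-(4-benzyloxy-3,5-dimethoxybenzyl)-4-(3,4,5-trimethoxyphenyl)but-3-yn-1-ol | COc1cc(C[C@@H](CO)C#Cc2cc(OC)c(OC)c(OC)c2)cc(OC)c1OCc1ccccc1
A2 | alternative 1 | (R,E)-4-(4-benzyloxy-3,5-dimethoxybenzyl)-3-(3,4,5-trimethoxybenzylidene)dihydrofuran-2(3H)-one | COc1cc(C[C@H]2COC(=O)/C2=C/c2cc(OC)c(OC)c(OC)c2)cc(OC)c1OCc1ccccc1
A3 | alternative 2 | methyl 4-oxobutanoate | COC(=O)CCC=O
A4 | alternative 2 | 2,6-dimethoxy-4-methylidenecyclohexa-2,5-dien-1-one | COC1=CC(=C)C=C(OC)C1=O
A5 | alternative 2 | methyl (R)-3-formyl-4-(4-hydroxy-3,5-dimethoxyphenyl)butanoate | COc1cc(C[C@H](CC(=O)OC)C=O)cc(OC)c1O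
A6 | alternative 2 | (R)-4-(4-hydroxy-3,5-dimethoxybenzyl)dihydrofuran-2(3H)-one | COc1cc(C[C@H]2COC(=O)C2)cc(OC)c1O
A7 | alternative 2 | 3,4,5-trimethoxybenzyl bromide | COc1cc(CBr)cc(OC)c1OC
A8 | alternative 3 | (R)-5-[(1R,2S,5R)-2-isopropyl-5-methylcyclohexyloxy]furan-2(5H)-one | O=C1C=C[C@H](O[C@@H]2C[C@H](C)CC[C@H]2C(C)C)O1
A9 | alternative 3 | 2-(4-benzyloxy-3,5-dimethoxyphenyl)-1,3-dithiane | COc1cc(C2SCCCS2)cc(OC)c1OCc1ccccc1
A10 | alternative 3 | (3R,4R,5R)-4-[2-(4-benzyloxy-3,5-dimethoxyphenyl)-1,3-dithian-2-yl]-5-[(1R,2S,5R)-2-isopropyl-5-methylcyclohexyloxy]-3-(3,4,5-trimethoxybenzyl)dihydrofuran-2(3H)-one | COc1cc(C2(SCCCS2)[C@H]2[C@H](O[C@@H]3C[C@H](C)CC[C@H]3C(C)C)OC(=O)[C@@H]2Cc2cc(OC)c(OC)c(OC)c2)cc(OC)c1OCc1ccccc1
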